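Substrate is the account to keep. A used partner puts one substrate into target, and each target lost takes one more into side product, so the partner charge could claim 1.40 times the substrate charge. That makes substrate the limiting reagent.

    substrate + partner → target, rate k1*[substrate]^1.5*[partner] (k1 = 0.057 L¹·⁵ mol⁻¹·⁵ s⁻¹, Ea1 = 56.0 kJ mol⁻¹)
    substrate + target ⇌ idle adduct, settled at all times (K2 = 31 L mol⁻¹, ΔH2 = −57.0 kJ mol⁻¹)
    substrate + target → side product (k3 = 0.037 L mol⁻¹ s⁻¹, Ea3 = 52.0 kJ mol⁻¹)
    (constants at 25 °C)

| flask | substrate | partner | temperature | time |
|---|---|---|---|---|
| cedar | 0.15 M | 0.700 equiv | 65 °C | 1.5 min |
| maple | 0.15 M | 0.700 equiv | 25 °C | 1.5 min |
| larch | 0.15 M | 0.700 equiv | 45 °C | 1.5 min |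

- percentages count the substrate that a species holds: one idle adduct or side product counts as two
- target is meant together with its idle adduct
- at 25 °C the constants are as listed, elsewhere as the activation energies and enthalpies make them
- in an amount of target, one idle adduct counts as one target

- the flask that comes out highest in amount of target, in percent of the substrate charged, or "all alike" when all lie within 1.5 percentage points (cedar / maple / larch / all alike)
- target at the end, in percent of the substrate charged, cedar
- target at the end, in percent of the substrate charged, maple
- target at the end, in percent of the substrate charged, larch

Open an entry for each form in each flask: unbound substrate, free target, idle adduct and side product, the last two counted double. Target counted with its adduct grows by the making step and shrinks by the loss step, which acts on free target. Set the two rates equal. Counted target then stands at the ratio of the two rate constants, times the root of [substrate], times [partner], times one plus the adduct constant times [substrate].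

Work this out for cedar at the start. There the adduct constant has dropped to 2.04 L mol⁻¹, and the level comes to 66.0% of the charge. Call this the balance level: below it target climbs, above it target falls, and it sinks as the flask consumes substrate and partner.

Maple starts at 236%, above the whole charge, so its clock counts. With substrate held at its charge and the loss step set aside, the making step gives an estimate of 18.0% for maple in 1.5 min. With substrate held at its charge, cedar's partner has a half-life of 0.241 min, far shorter than the time, so cedar should meet its sinking level early. The hand stops here, with larch unranked.

The forecast says 14.5% for cedar, 14.8% for maple and 23% for larch, with larch highest, as “fast enough to convert while the adduct still shields some of the target”.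

The flasks give 14.1% for cedar, 14.0% for maple and 22.7% for larch, so larch stands highest, as forecast. Cedar ends with 68.5% of the substrate in side product. Scale the balance level to cedar's final substrate and partner: it comes to 6.71%, and counted target stands above it at 14.1%, so in cedar loss is outrunning making at that moment.

Now charge cedar with 1.20 equiv of partner. At fixed [substrate] the level is proportional to [partner], so it starts at 113%, and cedar's final figure scaled by the same factor gives a rough estimate of 24.2%. The computed neighbour holds 26.0%, more than the 22.7% of larch at its 0.700 equiv of partner.

Its constants were drawn at random within sensible limits; the rest is arithmetic.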